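The data are simulated for substances that don't exist.

The ratio of G to D in the charge comes first, and we want it before we touch the bath. The decision is whether dawn's heat is worth having over summer's, or whether the next change belongs in the recipe.

| setting | cedar | elm | oak | summer | dawn |
|---|---|---|---|---|---|
| D | 16 mM | 16 mM | 32 mM | 16 mM | 16 mM |
| G | 8 mM | 8 mM | 8 mM | 8.00 mM | 8.00 mM |
| X | 0.54 mM | 1.2 mM | 0.80 mM | 0.80 mM | 0.80 mM |
| temperature | 45 °C | 65 °C | 45 °C | 50 °C | 80 °C |
| remark | run made earlier | run made earlier | run made earlier |  |  |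
| time |  |  |  | 1.5 h | 1.5 h |

| run | time / min | L / % | D / % |
|---|---|---|---|
| cedar | 8.00 | 10 | 89 |
| cedar | 15.0 | 18 | 78 |
| cedar | 40.0 | 36 | 64 |
| cedar | 90.0 | 53 | 50 |
| elm | 6.00 | 37 | 56 |
| elm | 15.0 | 49 | 40 |
| elm | 30.0 | 48 | 43 |
| elm | 40.0 | 53 | 44 |
| oak | 25.0 | 15 | 75 |
| oak | 50.0 | 24 | 72 |
| oak | 60.0 | 28 | 70 |
| oak | 90.0 | 28 | 72 |

(each reading ± 2 percentage points)



- which flask leads in amount of L, in percent of the D charged ("all alike" within 1.5 percentage points) (summer / dawn / all alike)
- how much L is there at the end, in percent of the D charged: summer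
- how much L is there at the end, in percent of the D charged: dawn

We name the ceiling 50.0%: the G charged over the D charged, which is the L, in percent of the D charged, that one L per G allows. In summer and dawn G, at 8.00 mM against 16 mM of D, is the smaller charge, so we take it as the limiting reagent. The readings follow this ratio. Cedar's last reading is 53% against that ceiling, and the last reading of oak, with twice the D, is 28% against 25.0%, each 3 percentage points above it with a scatter of 2 points.

The doubt is whether summer gets there in 1.5 h. Cedar's 36% at 40.0 min gives, as a reading, a rate for closing the gap to the ceiling. We suppose that rate goes with X and allow nothing for the warmer bath, so at summer's 0.80 mM of X it is 0.0471 min⁻¹. Over 1.5 h that leaves 0.72 points below the ceiling, less than the margin of 1.5 points. By this reckoning summer's gap is already inside the margin, so we see little for more heat to win there. Its risk we read from elm at 65 °C, where L goes 49%, 48%, 53% from 15.0 min to 40.0 min and shows no fall beyond the scatter. We expect both flasks at the ceiling, so our decision is to keep summer's temperature and, for more L, to change the ratio.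

The forecast calls the flasks all alike, with summer at 50% and dawn at 49%, on the ground that “The plateaus show G is limiting”.

Summer ends at 50.0% of L and dawn at 50.0%, so the two stand all alike.

    D + X → Z (k = 8.40 L mol⁻¹ s⁻¹, Ea = 41.0 kJ mol⁻¹)
    G + Z ⇌ J (K = 130 L mol⁻¹, k = 12.0 L mol⁻¹ s⁻¹, Ea = 52.0 kJ mol⁻¹, ΔH = −45.0 kJ mol⁻¹)
    J ⇌ E + Q (K = 0.350 M, k = 3.80 s⁻¹, Ea = 84.0 kJ mol⁻¹, ΔH = −14.0 kJ mol⁻¹)
    Q → X + L (k = 1.70 s⁻¹, Ea = 92.0 kJ mol⁻¹)
    (constants at 80 °C)

Halfway, at 0.750 h, summer already holds 49.0% of L with 2.03% of its G left, and at 1.50 h G is down to 0.0152%. Summer and dawn both end on the ceiling of 50.0%. A neighbour of dawn charged with 9.6 mM of D, all else held, has a ceiling of 83.3% and ends at 83.3%.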